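**Plan**

Retrosynthesis: the C10–C11 epoxide oxygen and the two acetyl groups go first; the α-methylene γ-lactone is cut at O7–C16 and C16–C15 (loss of CO); the 14-membered ring is cut at C1–C14 and the chain at C7–C8.
Enabling feature: the α-methylene γ-lactone fused across C7–C8 (ring atoms O7, C7, C8, C15, C16; exocyclic C17) is the sum of a C7 hydroxyl, a C8 ethynyl group and one CO.
Forward: fragment A (C1–C7, from (S)-citronellal) and fragment B (C8–C14, from pent-4-yn-1-ol) are joined at C7–C8 by a chiral allenylstannane addition; the carbocycle is closed at C1–C14 by an alkenyl iodide–aldehyde coupling; the lactone ring is closed by palladium and CO; the epoxide comes last.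
Stereochemistry: C5 from citronellal; C6 by L-proline aminoxylation; C8 from a transfer-hydrogenated propargylic alcohol relayed through the allene axis; C7 by magnesium chelation in the same addition; C14 by oxazaborolidine reduction; C10/C11 by the Shi ketone.

Key step: step 26

Remarks.
- Numbering: ring carbons C1 (bearing the exocyclic methylene) to C14; C15, C16 and C17 are the lactone α-carbon, carbonyl carbon and methylene carbon. Descriptors of macrocyclic compounds use this numbering.
- Relative configuration: the target lactone is cis-fused (H7 and H8 on one face). The open-chain carbinol therefore needs O7 and the C9 branch syn across C6–C7–C8–C15 (equivalently, O7 and the ethynyl group anti along the ring backbone). An allenylstannane reacting through an open transition state gives this relationship; allenylzinc or allenylindium reagents (cyclic transition state) would give the trans-lactone series.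
- Acetal 5 and its successors up to 11 are mixtures of epimers at the acetal carbon; this centre is destroyed in step 8.
- Assumption: commercial (S)-citronellal of high enantiomeric purity; diastereomers from its minor enantiomer are removed at diol 4.
- The C7 hydroxyl stays free from step 19 to step 26; the oxidations and the silylation in between are chosen to discriminate against it.

**Fragment A (C1–C7)**

Step 1
Reactants: 1 (S)-citronellal
Product: 3 (2R,3S)-2-(anilinooxy)-3,7-dimethyloct-6-en-1-ol, via α-anilinooxy aldehyde 2 (not isolated)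
Conditions: PhNO, L-proline (20 mol%), MeCN, −20 °C; then NaBH4, EtOH, 0 °C
Reagents that add atoms: nitrosobenzene, O=Nc1ccccc1
Why: Proline-catalysed α-aminoxylation, in which the enamine of 1 attacks the oxygen of nitrosobenzene held by the catalyst's carboxylic acid, should set C6 as R under catalyst control irrespective of C5, and reduction in the same flask prevents epimerisation of the α-oxy aldehyde.

Step 2
Reactants: 3 (2R,3S)-2-(anilinooxy)-3,7-dimethyloct-6-en-1-ol
Product: 4 (2R,3S)-3,7-dimethyloct-6-ene-1,2-diol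
Conditions: Zn dust, AcOH/EtOH, rt
Reagents that add atoms: none
Why: Reductive N–O cleavage by zinc in acetic acid should free the diol without touching the trisubstituted olefin or either stereocentre.

Step 3
Reactants: 4 (2R,3S)-3,7-dimethyloct-6-ene-1,2-diol
Product: 5 (4R)-2-(4-methoxyphenyl)-4-[(2S)-6-methylhept-5-en-2-yl]-1,3-dioxolane
Conditions: 4-MeOC6H4CH(OMe)2, PPTS (cat.), CH2Cl2, rt
Reagents that add atoms: 4-methoxybenzaldehyde dimethyl acetal, COc1ccc(cc1)C(OC)OC
Why: Acid-catalysed transacetalisation gives the five-membered p-methoxybenzylidene acetal, which masks O6 and O7 during chain extension and later delivers the O6 p-methoxybenzyl ether.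

Step 4
Reactants: 5 p-methoxybenzylidene acetal
Product: 7 (4S)-4-[(4R)-2-(4-methoxyphenyl)-1,3-dioxolan-4-yl]pentan-1-ol, via aldehyde 6 (not isolated)
Conditions: O3, CH2Cl2/MeOH, −78 °C (Sudan Red 7B end point); then NaBH4, −78 → 0 °C
Reagents that add atoms: ozone, [O-][O+]=O
Why: Ozonolysis with reductive work-up should cleave the electron-rich trisubstituted olefin before the acetal C–H is attacked when ozone is dosed to an indicator end point, and NaBH4 reduces the C2 aldehyde in the same flask.

Step 5
Reactants: 7 primary alcohol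
Product: 8 (4R)-4-[(2S)-5-iodopentan-2-yl]-2-(4-methoxyphenyl)-1,3-dioxolane
Conditions: I2, PPh3, imidazole, CH2Cl2, 0 °C → rt
Reagents that add atoms: iodine, II
Why: Appel-type iodination of a primary alcohol under imidazole-buffered conditions should leave the acetal intact.

Step 6
Reactants: 8 primary iodide
Product: 9 (4R)-4-[(2S)-hept-6-yn-2-yl]-2-(4-methoxyphenyl)-1,3-dioxolane
Conditions: LiC≡CH·H2NCH2CH2NH2, DMSO, 10 °C → rt
Reagents that add atoms: lithium acetylide–ethylenediamine complex, [Li]C#C.NCCN
Why: SN2 alkylation of lithium acetylide by an unhindered primary iodide in DMSO installs C1 and the future methylene carbon.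

Step 7
Reactants: 9 terminal alkyne
Product: 11 (4R)-4-[(2S)-6-iodohept-6-en-2-yl]-2-(4-methoxyphenyl)-1,3-dioxolane, via alkenylalane 10 (not isolated)
Conditions: NiCl2(dppp) (3 mol%), i-Bu2AlH (1.3 equiv), THF, 0 °C → rt; then I2, −78 → 0 °C
Reagents that add atoms: iodine, II
Why: Nickel-catalysed α-selective hydroalumination of a terminal alkyl alkyne places aluminium on the internal carbon and iodinolysis of the C–Al bond gives the 2-iodo-1-alkene, while THF-coordinated i-Bu2AlH should spare the acetal.

Step 8
Reactants: 11 alkenyl iodide acetal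
Product: 12 (2R,3S)-7-iodo-2-(4-methoxybenzyloxy)-3-methyloct-7-en-1-ol
Conditions: i-Bu2AlH (3 equiv), CH2Cl2, −78 → 0 °C
Reagents that add atoms: none
Why: Regioselective reductive opening of the benzylidene-type acetal: aluminium binds the less hindered primary oxygen and hydride goes to the acetal carbon, so the p-methoxybenzyl group stays on the secondary O6.

Step 9
Reactants: 12 primary alcohol
Product: 13 (2R,3S)-7-iodo-2-(4-methoxybenzyloxy)-3-methyloct-7-enal (fragment A)
Conditions: Dess–Martin periodinane, NaHCO3, CH2Cl2, 0 °C → rt; used crude at once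
Reagents that add atoms: none
Why: Buffered Dess–Martin oxidation should give the α-alkoxy aldehyde without epimerisation at C6.

**Fragment B (C8–C14)**

Step 10
Reactants: 14 pent-4-yn-1-ol
Product: 15 tert-butyldimethyl(pent-4-yn-1-yloxy)silane
Conditions: TBSCl, imidazole, CH2Cl2, rt
Reagents that add atoms: tert-butyldimethylsilyl chloride, CC(C)(C)[Si](C)(C)Cl
Why: Standard silylation of a primary alcohol.

Step 11
Reactants: 15 silyl-protected pentynol
Product: 18 (E)-7-(tert-butyldimethylsilyloxy)-4-methylhept-3-en-1-ol, via alkenylalane 16 (not isolated), via lithium alanate 17 (not isolated)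
Conditions: Me3Al, Cp2ZrCl2 (25 mol%), CH2Cl2, 0 °C → rt; volatiles removed; n-BuLi, THF/hexane, −78 °C; ethylene oxide, −78 → 0 °C
Reagents that add atoms: trimethylaluminium, C[Al](C)C; ethylene oxide, C1CO1
Why: Negishi zirconium-catalysed carboalumination adds methyl and aluminium syn across the alkyne (methyl to the internal carbon), which fixes the 10E olefin, and the lithium alanate opens ethylene oxide with retention of geometry.

Step 12
Reactants: 18 homoallylic alcohol
Product: 19 (E)-7-(tert-butyldimethylsilyloxy)-4-methylhept-3-enal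
Conditions: Dess–Martin periodinane, NaHCO3, CH2Cl2, 0 °C; used at once
Reagents that add atoms: none
Why: Buffered Dess–Martin oxidation; immediate use should avoid migration of the β,γ-double bond into conjugation.

Step 13
Reactants: 19 β,γ-unsaturated aldehyde
Product: 20 (5E)-9-(tert-butyldimethylsilyloxy)-6-methyl-1-(trimethylsilyl)non-5-en-1-yn-3-ol (racemic)
Conditions: HC≡CSiMe3, n-BuLi, THF, −78 °C; then 19, −78 °C
Reagents that add atoms: ethynyltrimethylsilane, C#C[Si](C)(C)C
Why: 1,2-Addition of a lithium acetylide to an aldehyde at low temperature; no stereocontrol is needed because the carbinol is oxidised next.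

Step 14
Reactants: 20 racemic propargylic alcohol
Product: 21 (5E)-9-(tert-butyldimethylsilyloxy)-6-methyl-1-(trimethylsilyl)non-5-en-1-yn-3-one
Conditions: Dess–Martin periodinane, NaHCO3, CH2Cl2, 0 °C
Reagents that add atoms: none
Why: Dess–Martin oxidation of a propargylic alcohol to the ynone under neutral conditions.

Step 15
Reactants: 21 ynone
Product: 22 (3S,5E)-9-(tert-butyldimethylsilyloxy)-6-methyl-1-(trimethylsilyl)non-5-en-1-yn-3-ol
Conditions: Ru[(S,S)-TsDPEN](p-cymene) (3 mol%), i-PrOH, rt
Reagents that add atoms: none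
Why: Noyori asymmetric transfer hydrogenation of an alkynyl ketone: the (S,S)-catalyst distinguishes the alkynyl from the alkyl flank and should give the S carbinol (C8) under neutral conditions that do not isomerise the skipped enone.

Step 16
Reactants: 22 (S)-silylalkynyl carbinol
Product: 23 (3S,5E)-9-(tert-butyldimethylsilyloxy)-6-methylnon-5-en-1-yn-3-ol
Conditions: K2CO3, MeOH, rt
Reagents that add atoms: none
Why: Methanolysis of the alkynyl C–Si bond; the primary silyl ether is stable to K2CO3 in methanol.

Step 17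
Reactants: 23 (S)-propargylic alcohol
Product: 24 (3S,5E)-9-(tert-butyldimethylsilyloxy)-6-methylnon-5-en-1-yn-3-yl methanesulfonate
Conditions: MsCl, Et3N, CH2Cl2, −78 °C
Reagents that add atoms: methanesulfonyl chloride, CS(=O)(=O)Cl
Why: Sulfonylation of the propargylic alcohol with retention at C8.

Step 18
Reactants: 24 (S)-propargylic mesylate
Product: 25 (M)-tributyl[(5E)-9-(tert-butyldimethylsilyloxy)-6-methylnona-1,2,5-trien-1-yl]stannane (fragment B)
Conditions: Bu3SnH, LiN(i-Pr)2, THF, 0 °C; CuBr·SMe2, −78 °C; then 24, −78 °C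
Reagents that add atoms: tributyltin hydride, CCCC[SnH](CCCC)CCCC
Why: SN2' displacement of a propargylic mesylate by a stannylcopper reagent occurs anti to the leaving group, so the S carbinol is translated into the M (aR) allene axis.

**Union, macrocycle, lactone, endgame**

Step 19
Reactants: 13 fragment A aldehyde; 25 fragment B allenylstannane
Product: 26 (4E,7S,8R,9R,10S)-1-(tert-butyldimethylsilyloxy)-7-ethynyl-14-iodo-9-(4-methoxybenzyloxy)-4,10-dimethylpentadeca-4,14-dien-8-ol (ring numbering: 5S,6R,7R,8S)
Conditions: MgBr2·OEt2 (3 equiv), CH2Cl2, −23 °C; 25 (1.3 equiv)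
Reagents that add atoms: none
Why: Lewis-acid-promoted SE2' addition of a chiral allenylstannane to an α-alkoxy aldehyde: magnesium chelates the aldehyde oxygen and O6 so that attack comes anti to the C5 branch (C7 R, 6,7-syn), the allene reacts at C8 anti to tin through an open transition state (C8 S, 7,8-syn), and both preferences coincide as a matched pair.

Step 20
Reactants: 26 coupled silyl ether
Product: 27 (4E,7S,8R,9R,10S)-7-ethynyl-14-iodo-9-(4-methoxybenzyloxy)-4,10-dimethylpentadeca-4,14-diene-1,8-diol
Conditions: HF·pyridine, pyridine, THF, 0 °C → rt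
Reagents that add atoms: none
Why: Buffered fluoride cleavage of the primary silyl ether should leave the p-methoxybenzyl ether, the alkenyl iodide and the alkyne intact.

Step 21
Reactants: 27 diol
Product: 28 (4E,7S,8R,9R,10S)-7-ethynyl-8-hydroxy-14-iodo-9-(4-methoxybenzyloxy)-4,10-dimethylpentadeca-4,14-dienal
Conditions: TEMPO (10 mol%), PhI(OAc)2, CH2Cl2, rt
Reagents that add atoms: none
Why: Oxoammonium oxidation (TEMPO with PhI(OAc)2) is selective for the primary alcohol over the hindered secondary C7 carbinol.

Step 22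
Reactants: 28 iodo hydroxy aldehyde
Product: 29 (5S,6R,7R,8S,10E)-8-ethynyl-6-(4-methoxybenzyloxy)-5,11-dimethyl-1-methylidenecyclotetradec-10-ene-7,14-diol (both C14 epimers)
Conditions: CrCl2 (10 equiv), NiCl2 (1 mol% of CrCl2), degassed DMSO/THF, rt, 2 mM, slow addition
Reagents that add atoms: none
Why: Nozaki–Hiyama–Kishi reaction: zerovalent nickel inserts into the C–I bond, transmetallation gives an alkenyl species of trivalent chromium that adds only to the aldehyde (free hydroxyl and alkyne tolerated) and closes the 14-membered ring at C1–C14 under high dilution; C14 is not controlled here and is set in steps 23 and 24.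

Step 23
Reactants: 29 macrocyclic diol (C14 epimers)
Product: 30 (5S,6R,7R,8S,10E)-8-ethynyl-7-hydroxy-6-(4-methoxybenzyloxy)-5,11-dimethyl-1-methylidenecyclotetradec-10-en-14-one
Conditions: MnO2 (activated, excess), CH2Cl2, rt
Reagents that add atoms: none
Why: MnO2 oxidises only the allylic C14 carbinol, leaves the saturated C7 carbinol and converges both epimers to one enone.

Step 24
Reactants: 30 macrocyclic enone
Product: 31 (5S,6R,7R,8S,10E,14S)-8-ethynyl-6-(4-methoxybenzyloxy)-5,11-dimethyl-1-methylidenecyclotetradec-10-ene-7,14-diol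
Conditions: (R)-2-methyl-CBS-oxazaborolidine (1 equiv), catecholborane (3 equiv), toluene, −78 °C
Reagents that add atoms: none
Why: Corey–Bakshi–Shibata reduction: the (R)-oxazaborolidine binds the ketone with the branched 1-methylenealkyl flank as the large group and should deliver hydride to give the 14S allylic alcohol under reagent control, catecholborane at −78 °C sparing the alkyne and olefins.

Step 25
Reactants: 31 (14S)-diol
Product: 32 (5S,6R,7R,8S,10E,14S)-14-(tert-butyldimethylsilyloxy)-8-ethynyl-6-(4-methoxybenzyloxy)-5,11-dimethyl-1-methylidenecyclotetradec-10-en-7-ol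
Conditions: TBSCl (1.2 equiv), imidazole, DMF, 0 °C
Reagents that add atoms: tert-butyldimethylsilyl chloride, CC(C)(C)[Si](C)(C)Cl
Why: Site-selective silylation: the allylic C14 hydroxyl is far less hindered than the C7 hydroxyl, which sits between two branched carbons.

Step 26
Reactants: 32 macrocyclic ethynyl carbinol
Product: 33 (5S,6R,7R,8S,10E,14S) cis-fused macrocyclic α-methylene γ-lactone (O7–C16(=O)–C15(=C17H2)–C8) with O6 p-methoxybenzyl ether and O14 TBS ether
Conditions: PdCl2 (10 mol%), PPh3 (20 mol%), SnCl2 (10 mol%), CO (7 atm), MeCN, 70 °C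
Reagents that add atoms: carbon monoxide, [C-]#[O+]
Why: Divalent palladium, CO and the C7 hydroxyl give an alkoxycarbonylpalladium species (O7–C16), the tethered alkyne inserts syn into the palladium–acyl bond (C16–C15), and protonolysis of the alkenylpalladium by the HCl released earlier frees the exocyclic methylene and returns divalent palladium, with SnCl2 as chloride-accepting co-catalyst. The closest known reaction type is the palladium-catalysed cyclocarbonylation of homopropargylic alcohols to α-methylene γ-butyrolactones, used here unchanged. The lactone ring closes in a 5-exo-dig mode. No stereocentre is created: C7 and C8 come from step 19 and their syn relationship becomes the cis ring fusion. The step needs the alkyne to insert in preference to the C1 methylene and the C10–C11 olefin, which the five-membered tether and the higher insertion aptitude of the alkyne secure. It also needs the C7 hydroxyl to be the only reacting oxygen function, which is secured by capping O14 as a silyl ether (no ionisable allylic alcohol) and O6 as a benzyl-type ether.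

Step 27
Reactants: 33 protected lactone
Product: 34 (5S,6R,7R,8S,10E,14S) α-methylene lactone with free C6 hydroxyl and O14 TBS ether
Conditions: DDQ, CH2Cl2/pH 7 buffer, 0 °C
Reagents that add atoms: none
Why: Oxidative cleavage of the p-methoxybenzyl ether by DDQ through the benzylic oxocarbenium ion, which water hydrolyses; the isolated olefins, the acrylate and the silyl ether should be inert.

Step 28
Reactants: 34 mono-silyl lactone
Product: 35 (5S,6R,7R,8S,10E,14S) α-methylene lactone 6,14-diol
Conditions: HF·pyridine, THF, 0 °C → rt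
Reagents that add atoms: none
Why: Fluoride cleavage of the secondary silyl ether under mildly acidic conditions avoids conjugate addition to the α-methylene lactone.

Step 29
Reactants: 35 lactone diol
Product: 36 (5S,6R,7R,8S,10E,14S) α-methylene lactone 6,14-diacetate
Conditions: Ac2O, pyridine, DMAP (cat.), CH2Cl2, 0 °C → rt
Reagents that add atoms: acetic anhydride, CC(=O)OC(C)=O
Why: DMAP-catalysed acetylation of both secondary hydroxyls.

Step 30
Reactants: 36 diacetate
Product: 37 target, (5S,6R,7R,8S,10R,11R,14S)-10,11-epoxide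
Conditions: D-fructose-derived Shi ketone (30 mol%), KHSO5 (as Oxone), K2CO3, Bu4NHSO4, MeCN/CH2(OMe)2/aq. Na2B4O7 buffer, 0 °C
Reagents that add atoms: potassium peroxymonosulfate, [K+].[O-]S(=O)(=O)OO
Why: Shi epoxidation: the chiral dioxirane from the D-fructose-derived ketone should epoxidise the electron-rich trisubstituted 10E olefin through a spiro transition state on the face that gives the 10R,11R epoxide, while the 1,1-disubstituted olefin (deactivated by the allylic acetate) and the electron-poor acrylate react much more slowly.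

**Compound list**

1 | (S)-citronellal, (3S)-3,7-dimethyloct-6-enal | CC(C)=CCC[C@H](C)CC=O | starting material
2 | (2R,3S)-2-(anilinooxy)-3,7-dimethyloct-6-enal | CC(C)=CCC[C@H](C)[C@@H](ONc1ccccc1)C=O | intermediate (not isolated)
3 | (2R,3S)-2-(anilinooxy)-3,7-dimethyloct-6-en-1-ol | CC(C)=CCC[C@H](C)[C@@H](ONc1ccccc1)CO | intermediate
4 | (2R,3S)-3,7-dimethyloct-6-ene-1,2-diol | CC(C)=CCC[C@H](C)[C@@H](O)CO | intermediate
5 | (4R)-2-(4-methoxyphenyl)-4-[(2S)-6-methylhept-5-en-2-yl]-1,3-dioxolane (acetal epimers) | CC(C)=CCC[C@H](C)[C@@H]1COC(c2ccc(OC)cc2)O1 | intermediate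
6 | (4S)-4-[(4R)-2-(4-methoxyphenyl)-1,3-dioxolan-4-yl]pentanal | O=CCC[C@H](C)[C@@H]1COC(c2ccc(OC)cc2)O1 | intermediate (not isolated)
7 | (4S)-4-[(4R)-2-(4-methoxyphenyl)-1,3-dioxolan-4-yl]pentan-1-ol | OCCC[C@H](C)[C@@H]1COC(c2ccc(OC)cc2)O1 | intermediate
8 | (4R)-4-[(2S)-5-iodopentan-2-yl]-2-(4-methoxyphenyl)-1,3-dioxolane | ICCC[C@H](C)[C@@H]1COC(c2ccc(OC)cc2)O1 | intermediate
9 | (4R)-4-[(2S)-hept-6-yn-2-yl]-2-(4-methoxyphenyl)-1,3-dioxolane | C#CCCC[C@H](C)[C@@H]1COC(c2ccc(OC)cc2)O1 | intermediate
10 | diisobutyl{(6S)-6-[(4R)-2-(4-methoxyphenyl)-1,3-dioxolan-4-yl]hept-1-en-2-yl}alane | C=C([Al](CC(C)C)CC(C)C)CCC[C@H](C)[C@@H]1COC(c2ccc(OC)cc2)O1 | intermediate (not isolated)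
11 | (4R)-4-[(2S)-6-iodohept-6-en-2-yl]-2-(4-methoxyphenyl)-1,3-dioxolane | C=C(I)CCC[C@H](C)[C@@H]1COC(c2ccc(OC)cc2)O1 | intermediate
12 | (2R,3S)-7-iodo-2-(4-methoxybenzyloxy)-3-methyloct-7-en-1-ol | C=C(I)CCC[C@H](C)[C@@H](OCc1ccc(OC)cc1)CO | intermediate
13 | (2R,3S)-7-iodo-2-(4-methoxybenzyloxy)-3-methyloct-7-enal (fragment A) | C=C(I)CCC[C@H](C)[C@@H](OCc1ccc(OC)cc1)C=O | intermediate
14 | pent-4-yn-1-ol | C#CCCCO | starting material
15 | tert-butyldimethyl(pent-4-yn-1-yloxy)silane | C#CCCCO[Si](C)(C)C(C)(C)C | intermediate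
16 | (E)-[5-(tert-butyldimethylsilyloxy)-2-methylpent-1-en-1-yl]dimethylalane | C[Al](C)/C=C(\C)CCCO[Si](C)(C)C(C)(C)C | intermediate (not isolated)
17 | lithium butyl[(E)-5-(tert-butyldimethylsilyloxy)-2-methylpent-1-en-1-yl]dimethylaluminate | [Li+].CCCC[Al-](C)(C)/C=C(\C)CCCO[Si](C)(C)C(C)(C)C | intermediate (not isolated)
18 | (E)-7-(tert-butyldimethylsilyloxy)-4-methylhept-3-en-1-ol | OCC/C=C(\C)CCCO[Si](C)(C)C(C)(C)C | intermediate
19 | (E)-7-(tert-butyldimethylsilyloxy)-4-methylhept-3-enal | O=CC/C=C(\C)CCCO[Si](C)(C)C(C)(C)C | intermediate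
20 | (5E)-9-(tert-butyldimethylsilyloxy)-6-methyl-1-(trimethylsilyl)non-5-en-1-yn-3-ol (racemic) | C[Si](C)(C)C#CC(O)C/C=C(\C)CCCO[Si](C)(C)C(C)(C)C | intermediate
21 | (5E)-9-(tert-butyldimethylsilyloxy)-6-methyl-1-(trimethylsilyl)non-5-en-1-yn-3-one | C[Si](C)(C)C#CC(=O)C/C=C(\C)CCCO[Si](C)(C)C(C)(C)C | intermediate
22 | (3S,5E)-9-(tert-butyldimethylsilyloxy)-6-methyl-1-(trimethylsilyl)non-5-en-1-yn-3-ol | C[Si](C)(C)C#C[C@@H](O)C/C=C(\C)CCCO[Si](C)(C)C(C)(C)C | intermediate
23 | (3S,5E)-9-(tert-butyldimethylsilyloxy)-6-methylnon-5-en-1-yn-3-ol | C#C[C@@H](O)C/C=C(\C)CCCO[Si](C)(C)C(C)(C)C | intermediate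
24 | (3S,5E)-9-(tert-butyldimethylsilyloxy)-6-methylnon-5-en-1-yn-3-yl methanesulfonate | C#C[C@@H](OS(C)(=O)=O)C/C=C(\C)CCCO[Si](C)(C)C(C)(C)C | intermediate
25 | (M)-tributyl[(5E)-9-(tert-butyldimethylsilyloxy)-6-methylnona-1,2,5-trien-1-yl]stannane (fragment B) | CCCC[Sn](CCCC)(CCCC)C([H])=[C@]=C([H])C/C=C(\C)CCCO[Si](C)(C)C(C)(C)C | intermediate
26 | (4E,7S,8R,9R,10S)-1-(tert-butyldimethylsilyloxy)-7-ethynyl-14-iodo-9-(4-methoxybenzyloxy)-4,10-dimethylpentadeca-4,14-dien-8-ol | C=C(I)CCC[C@H](C)[C@@H](OCc1ccc(OC)cc1)[C@H](O)[C@H](C#C)C/C=C(\C)CCCO[Si](C)(C)C(C)(C)C | intermediate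
27 | (4E,7S,8R,9R,10S)-7-ethynyl-14-iodo-9-(4-methoxybenzyloxy)-4,10-dimethylpentadeca-4,14-diene-1,8-diol | C=C(I)CCC[C@H](C)[C@@H](OCc1ccc(OC)cc1)[C@H](O)[C@H](C#C)C/C=C(\C)CCCO | intermediate
28 | (4E,7S,8R,9R,10S)-7-ethynyl-8-hydroxy-14-iodo-9-(4-methoxybenzyloxy)-4,10-dimethylpentadeca-4,14-dienal | C=C(I)CCC[C@H](C)[C@@H](OCc1ccc(OC)cc1)[C@H](O)[C@H](C#C)C/C=C(\C)CCC=O | intermediate
29 | (5S,6R,7R,8S,10E)-8-ethynyl-6-(4-methoxybenzyloxy)-5,11-dimethyl-1-methylidenecyclotetradec-10-ene-7,14-diol (C14 epimers) | C=C1CCC[C@H](C)[C@@H](OCc2ccc(OC)cc2)[C@H](O)[C@H](C#C)C/C=C(\C)CCC1O | intermediate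
30 | (5S,6R,7R,8S,10E)-8-ethynyl-7-hydroxy-6-(4-methoxybenzyloxy)-5,11-dimethyl-1-methylidenecyclotetradec-10-en-14-one | C=C1CCC[C@H](C)[C@@H](OCc2ccc(OC)cc2)[C@H](O)[C@H](C#C)C/C=C(\C)CCC1=O | intermediate
31 | (5S,6R,7R,8S,10E,14S)-8-ethynyl-6-(4-methoxybenzyloxy)-5,11-dimethyl-1-methylidenecyclotetradec-10-ene-7,14-diol | C=C1CCC[C@H](C)[C@@H](OCc2ccc(OC)cc2)[C@H](O)[C@H](C#C)C/C=C(\C)CC[C@@H]1O | intermediate
32 | (5S,6R,7R,8S,10E,14S)-14-(tert-butyldimethylsilyloxy)-8-ethynyl-6-(4-methoxybenzyloxy)-5,11-dimethyl-1-methylidenecyclotetradec-10-en-7-ol | C=C1CCC[C@H](C)[C@@H](OCc2ccc(OC)cc2)[C@H](O)[C@H](C#C)C/C=C(\C)CC[C@@H]1O[Si](C)(C)C(C)(C)C | intermediate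
33 | (5S,6R,7R,8S,10E,14S) cis-fused α-methylene γ-lactone, O6 p-methoxybenzyl ether, O14 TBS ether | C=C1CCC[C@H](C)[C@@H](OCc2ccc(OC)cc2)[C@@H]3OC(=O)C(=C)[C@@H]3C/C=C(\C)CC[C@@H]1O[Si](C)(C)C(C)(C)C | intermediate
34 | (5S,6R,7R,8S,10E,14S) α-methylene lactone, C6 hydroxyl, O14 TBS ether | C=C1CCC[C@H](C)[C@@H](O)[C@@H]2OC(=O)C(=C)[C@@H]2C/C=C(\C)CC[C@@H]1O[Si](C)(C)C(C)(C)C | intermediate
35 | (5S,6R,7R,8S,10E,14S) α-methylene lactone 6,14-diol | C=C1CCC[C@H](C)[C@@H](O)[C@@H]2OC(=O)C(=C)[C@@H]2C/C=C(\C)CC[C@@H]1O | intermediate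
36 | (5S,6R,7R,8S,10E,14S) α-methylene lactone 6,14-diacetate | C=C1CCC[C@H](C)[C@@H](OC(C)=O)[C@@H]2OC(=O)C(=C)[C@@H]2C/C=C(\C)CC[C@@H]1OC(C)=O | intermediate
37 | CNP0323853.2, (5S,6R,7R,8S,10R,11R,14S)-6,14-diacetoxy-10,11-epoxy α-methylene lactone | C=C1CCC[C@H](C)[C@@H](OC(C)=O)[C@@H]2OC(=O)C(=C)[C@@H]2C[C@H]2O[C@]2(C)CC[C@@H]1OC(C)=O | target

**Step count and risks**

Total: 30 steps. Longest linear sequence: 21 steps (steps 1–9, then 19–30; the branch through steps 10–18 is of equal length).

Step 26 (lactone annulation). What may go wrong: slow alkoxycarbonylation at the crowded C7 hydroxyl, so that alkyne oligomerisation or loss of the p-methoxybenzyl ether to the tin Lewis acid takes over. Fallback: the event is split into two known operations. Starting from 32, α-selective hydroalumination (NiCl2(dppp), i-Bu2AlH, THF) and iodinolysis convert the ethynyl group into a 1-iodoethenyl group, giving the (5S,6R,7R,8R,10E,14S)-8-(1-iodoethenyl) carbinol F1 (8R only by priority change, same spatial arrangement). Carbonylative lactonisation of F1 with Pd(PPh3)4 (zerovalent palladium), CO (1 atm) and Et3N in MeCN at 60 °C proceeds by oxidative addition, CO insertion and capture of the acylpalladium by the C7 hydroxyl. It forms the same O7–C16 and C16–C15 bonds and returns to the route at 33.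

Step 30 (epoxidation). What may go wrong: poor facial selectivity if the conformational bias of the 14-membered ring opposes the chiral dioxirane, together with partial hydrolysis of the acetates at pH 10.5. Fallback: the ring's own bias is used instead of fought. Starting from 36, NBS in aqueous DME at 0 °C forms the bromonium ion on the face that electrophiles prefer, and water opens it at the tertiary C11 from the opposite face to give the (10S,11R)-10-bromo-11-hydroxy diacetate F2. Cs2CO3 in MeCN then closes the epoxide by displacing bromide at C10 with inversion, so the oxygen ends up on the face opposite to the one first attacked; this returns to the route at 37.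

Step 24 (C14 reduction). What may go wrong: poor facial selectivity if the macrocyclic enone offers the oxazaborolidine two flanks of similar size or the ring conformation shields the required face. Fallback: C14 is set by inversion instead of reduction. Starting from 29, the C14 epimers are separated; the 14S epimer is 31 itself. The 14R epimer undergoes Mitsunobu inversion (4-nitrobenzoic acid, PPh3, diisopropyl azodicarboxylate, THF, 0 °C), in which the unhindered allylic hydroxyl reacts and the crowded C7 hydroxyl does not, to give the (5S,6R,7R,8S,10E,14S)-14-(4-nitrobenzoate) F3. K2CO3 in MeOH cleaves the ester and returns to the route at 31.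

**Further compounds**

F1 | step 26 | (5S,6R,7R,8R,10E,14S)-14-(tert-butyldimethylsilyloxy)-8-(1-iodoethenyl)-6-(4-methoxybenzyloxy)-5,11-dimethyl-1-methylidenecyclotetradec-10-en-7-ol | C=C1CCC[C@H](C)[C@@H](OCc2ccc(OC)cc2)[C@H](O)[C@H](C(I)=C)C/C=C(\C)CC[C@@H]1O[Si](C)(C)C(C)(C)C
F2 | step 30 | (5S,6R,7R,8S,10S,11R,14S)-10-bromo-11-hydroxy α-methylene lactone 6,14-diacetate | C=C1CCC[C@H](C)[C@@H](OC(C)=O)[C@@H]2OC(=O)C(=C)[C@@H]2C[C@H](Br)[C@](C)(O)CC[C@@H]1OC(C)=O
F3 | step 24 | (5S,6R,7R,8S,10E,14S)-8-ethynyl-7-hydroxy-6-(4-methoxybenzyloxy)-5,11-dimethyl-1-methylidenecyclotetradec-10-en-14-yl 4-nitrobenzoate | C=C1CCC[C@H](C)[C@@H](OCc2ccc(OC)cc2)[C@H](O)[C@H](C#C)C/C=C(\C)CC[C@@H]1OC(=O)c3ccc(cc3)[N+](=O)[O-]
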